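Remark on the chemistry: chromone numbering is used throughout (O1, C2, C3, C4, C4a, C5–C8, C8a; ring B primed). The benzaldehyde carbons of the benzoin precursor map as CHO → C4, C1 → C4a, C2 → C8a, C3 → C8, C4 → C7, C5 → C6, C6 → C5; with this mapping the precursor and the adduct carry every substituent in the right place and need no structural correction. The adduct is made as the racemate because its only stereocentre is removed in the next step.

## Structural features

The target is an isoflavone: a 4H-chromen-4-one (benzo ring A fused to pyranone ring C) that carries a 2,4,5-trimethoxyphenyl group (ring B) on C3 through the C3–C1' single bond. Ring A is fully substituted, with OH on C5, a prenyl (3-methylbut-2-enyl) chain on C6, OMe on C7 and OH on C8, so that C5 and C8 form a para-hydroquinone. There is no stereocentre and no stereogenic double bond, so no stereocentres stand next to each other and the problem is one of regiochemistry and of functional-group timing. The hydroquinone is easily oxidised by air to the 5,8-quinone. The prenyl group next to the C5 hydroxyl cyclises to a dimethylchroman or hydrates under acid. Ring B has a 2',5'-dimethoxy relationship that strong one-electron oxidants turn into a quinone. The real difficulty is to place four different groups in a fixed order around ring A, and to tell the oxygens on C5, C8 and C8a (O1) apart from each other and from the C7 methoxy group while four methyl ethers stay intact. The key step exploits the fact that C3 and C4 are neighbours that can both start as carbonyl carbons: C4 as an aldehyde on C4a, and C3 as the aryl ketone hung from the C8a oxygen through the C2 methylene. Joining them with reversed polarity closes ring C, and the C3 hydroxyl and a C2 hydrogen that result are exactly the water that must be lost to form the C2=C3 bond.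

## Logic of the disconnections

**19 to 14 and 17.** The C6–C1'' bond of the prenyl chain is cut first. C6 is the only hydrogen-bearing carbon of ring A, and in the quinone oxidation level of 14 it is the only position at which a new C–C bond can be followed by re-aromatisation. Removing the acid-sensitive side chain last means that no earlier step has to tolerate it. The forward step must deliver the linear prenyl isomer, must attack ring A and not C2 of ring C, and must end at the hydroquinone level.

**17 to 15.** The C–Sn bond is cut; 15 supplies all five carbons of the side chain. The forward step must give the primary allylic stannane.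

**14 to 13 to 12.** No skeletal bond is cut here. The quinone of 14 is traced back to the hydroquinone 13, and the two free hydroxyls of 13 to the two isopropyl ethers of 12. Isopropyl is kept for O5 and O8 because it can be removed by a Lewis acid without loss of the four methyl ethers, and because it is inert to thiolate, carbonate, the carbene catalyst and the dehydrating agent. The oxidant must spare ring B.

**12 to 11.** Water is added back across C2=C3, giving the tertiary C3 carbinol of 11. This turns the flat chromone into an alpha-ketol whose C3–C4 bond can be made from two carbonyl groups. The forward dehydration must run toward C2, the only carbon with a beta-hydrogen, under conditions that do not cleave the isopropyl ethers.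

**11 to 10.** The C3–C4 bond is cut, opening ring C to the keto-aldehyde 10. This is the strategic cut: it removes one ring, one skeletal bond and the only stereocentre of the route, and leaves an acyclic ether in which every oxygen of ring A is already in place. The forward step must couple an aldehyde with a ketone in preference to aldehyde self-condensation and to aldol closure of the alpha-aryloxy methylene.

**10 to 6 and 9.** The O1–C2 ether bond is cut. This divides the molecule into two halves of similar size and fixes O1 as the single free phenol of 6. The forward alkylation must stop at the ether and not run on to a benzofuran.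

**9 to 7 and 8.** The C1'–C(=O) bond is cut. The three methoxy groups of 7 direct the acylation to the one carbon that gives the 2,4,5-pattern. The Lewis acid must not remove the methyl ether ortho to the new ketone.

**6 to 4.** The C4a–CHO bond is cut. The free hydroxyl of 4 directs the formyl group to its only free ortho carbon; the para carbon must not react.

**4 to 3 to 2 to 1.** One O–CH3 bond, then two O–isopropyl bonds, then the quinone/hydroquinone redox change are undone. Compound 3 has a mirror plane through C2 and C5, so its two methyl ethers are equivalent and removal of either gives the same phenol; that oxygen becomes O1. The forward demethylation must stop after one methyl group and must not touch the isopropyl groups.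

## Other disconnections considered

**Alternative 1:** The cut is the C4a–C5 bond of ring A, with the C8–C8a bond made one step earlier when ring C is attached to a four-membered ring. In the forward sense the enol ether A4 (the ethylene ketal of 2,3-dihydropyran-4-one) would be lithiated at its oxygen-bearing vinyl carbon and added to the squarate-derived dione A3 at the carbonyl next to the methoxy-bearing carbon, the more ketone-like of the two. Heating the adduct A2 would open the cyclobutenone to a dienylketene, and six-electron closure with tautomerisation would give the hydroquinone A1 (Moore ring expansion).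
- In its favour: ring A would appear with all four substituents, prenyl included, in an order set by the squarate, with no electrophilic substitution, no Lewis acid and no tin. On prenyl placement this plan is better than the chosen one, whose last step is its least predictable. The thermal cascade needs no catalyst and is mechanistically as dependable as the benzoin closure. O1 is fixed as securely as in the chosen plan (equal).
- Against it: A1 has neither ring B nor the C2=C3 bond. Ketal removal would need acid in the presence of an ortho-prenyl hydroquinone, the combination that cyclises to a chroman. The hydroquinone would then need protection, C3 would need functionalisation, and a palladium-catalysed coupling would be needed to bring in the 2,4,5-trimethoxyphenyl group. A3 itself takes two or three steps from a dialkyl squarate, with an alpha/gamma question of its own in the prenyl addition.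
- Step economy: about four steps to A1 and six or more afterwards, against twelve in total for the chosen plan, which brings in ring B in the same operation that closes ring C.

**Alternative 2:** The cuts are C5–C6, C7–C8 and C4a–C5. Ring A would be assembled from the four-carbon unit A6 (2,3-diisopropoxycyclobutenone, supplying C8, C8a, C4a and C5) and the two-carbon ynol ether A7 (supplying C7 with its methoxy group and C6 with its prenyl group). Heating would open A6 to a vinylketene, which adds [2+2] to the electron-rich alkyne; the new vinylcyclobutenone opens again and the dienylketene closes to the phenol A5 (Danheiser benzannulation).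
- In its favour: it is convergent and a single thermal operation. The polarity of the ynol ether places methoxy and prenyl correctly. The C5 hydroxyl emerges free and ortho to the CH that must become C4a, a better setting for an ortho-acylation than anything in the chosen plan. No quinone or tin chemistry is needed.
- Against it: in A5 the oxygens on C8 and C8a carry the same isopropyl group, yet only the C8a oxygen may be freed to become O1. Differentiating them would require a cyclobutenone with two different alkoxy groups, at the cost of extra squarate steps. A7 is a volatile, acid-sensitive ynol ether. Rings C and B would still have to be built by ortho-acylation with a (2,4,5-trimethoxyphenyl)acetyl unit and a one-carbon insertion, under acidic conditions that an ortho-prenylphenol tolerates poorly.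
- Comparison: prenyl placement is better; the assignment of O1 is worse, since the chosen plan obtains O1 by removing one of two equivalent methyl groups. The pericyclic mechanism is well founded. In step count the plan is equal at best: about three steps to A6, two to A7, the annulation, and five or more to finish.

**Alternative 3:** The cut is the C4–C4a bond, and ring C would be closed by intramolecular Friedel–Crafts acylation. The phenol 4 of the chosen plan would be joined through its oxygen to C3 of a 2-(2,4,5-trimethoxyphenyl)acrylate by addition–elimination, and the ester hydrolysed to the acid A9. Trifluoroacetic anhydride would turn A9 into a mixed anhydride and acylium ion that attacks the ring carbon ortho to the aryloxy oxygen, giving the isoflavone A8, which is identical with 12.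
- In its favour: the chromone oxidation level is reached directly, so no carbinol stereocentre is made and erased and no dehydration is needed; on this point it is better. There is no aldehyde, so the formylation and the aldol hazard of the phenacyl ether disappear. The attacked carbon is the only free ortho position and is para to the C7 methoxy group, so regiochemistry is as secure as in the chosen plan (equal). From 4 it needs about four steps to reach 12, the same number as steps 4, 6, 7 and 8 of the chosen plan (equal), and it rejoins the same endgame.
- Against it: the acid and the aryloxy group must be cis on the double bond, as drawn for A9, or must isomerise under the reaction conditions. The acylium ion of a beta-aryloxyacrylic acid is a stabilised, weak electrophile, so forcing conditions may be needed. Under those conditions trifluoroacetylation of ring B or of the ring A carbon para to the aryloxy oxygen is conceivable, as is acid-induced loss of the isopropyl group next to the new carbonyl. The arylacetic ester is a further building block, two or three steps from 7.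
- Comparison: a stoichiometric strong electrophile in strong acid stands against a catalytic, nearly neutral carbene process. The alternative is a serious competitor on length, and the chosen plan is preferred for its milder bond-forming step.

Key step: step 7

## Route

**Step 1**
Reactants: 1 2,6-dimethoxy-1,4-benzoquinone
Product: 2 2,6-dimethoxybenzene-1,4-diol
Conditions: Na2S2O4, EtOAc/H2O, rt, Ar; used at once
Reagents that add atoms: none
Why: Dithionite reduction of a para-quinone to its hydroquinone is fast in a two-phase system; the electron-rich product is air-sensitive and is therefore carried on directly under argon.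

**Step 2**
Reactants: 2 2,6-dimethoxybenzene-1,4-diol
Product: 3 1,3-dimethoxy-2,5-di(propan-2-yloxy)benzene
Conditions: 2-bromopropane (5 equiv), K2CO3, DMF, 65 °C, Ar
Reagents that add atoms: 2-bromopropane, CC(C)Br
Why: Williamson ether synthesis on both phenoxides; the excess of the secondary bromide makes up for its partial elimination, and the hindered oxygen between the two methoxy groups is simply the slower one. Isopropyl is chosen because it survives thiolate, carbonate, the carbene and SOCl2 but is cleaved by BCl3 beside methyl ethers.

**Step 3**
Reactants: 3 1,3-dimethoxy-2,5-di(propan-2-yloxy)benzene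
Product: 4 3-methoxy-2,5-di(propan-2-yloxy)phenol
Conditions: NaSEt (2.5 equiv), DMF, 110 °C; aq. HCl work-up
Reagents that add atoms: none
Why: Thiolate SN2 dealkylation of an aryl methyl ether; the two methoxy groups are equivalent by symmetry, attack at CH3 is much faster than at the secondary carbon of an isopropyl ether, and the phenoxide formed deactivates the remaining methyl ether, so a single phenol should result.

**Step 4**
Reactants: 4 3-methoxy-2,5-di(propan-2-yloxy)phenol
Product: 6 2-hydroxy-4-methoxy-3,6-di(propan-2-yloxy)benzaldehyde, via benzylic alcohol 5 (not isolated)
Conditions: MgCl2, Et3N, (CH2O)n, MeCN, reflux; 1 M HCl work-up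
Reagents that add atoms: paraformaldehyde (formaldehyde units), C=O
Why: Magnesium-mediated ortho-formylation of a phenol (Casnati–Skattebøl reaction): the magnesium phenoxide delivers formaldehyde through a six-membered chelate to the only free ortho carbon, and the benzylic alkoxide 5 is oxidised by a second formaldehyde through Oppenauer-type hydride transfer. The para carbon is not reached because delivery is intramolecular.

**Step 5**
Reactants: 7 1,2,4-trimethoxybenzene; 8 bromoacetyl bromide
Product: 9 2-bromo-1-(2,4,5-trimethoxyphenyl)ethan-1-one
Conditions: AlCl3 (1.1 equiv), CH2Cl2, −10 → 0 °C, short time; ice/HCl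
Reagents that add atoms: none
Why: Friedel–Crafts acylation; C5 of 7 is para to one methoxy group and ortho to another and is the most nucleophilic unhindered position, which gives the 2,4,5-pattern. Low temperature and a short reaction time limit loss of the methyl ether ortho to the new ketone.

**Step 6**
Reactants: 6 2-hydroxy-4-methoxy-3,6-di(propan-2-yloxy)benzaldehyde; 9 2-bromo-1-(2,4,5-trimethoxyphenyl)ethan-1-one
Product: 10 4-methoxy-2-[2-oxo-2-(2,4,5-trimethoxyphenyl)ethoxy]-3,6-di(propan-2-yloxy)benzaldehyde
Conditions: K2CO3 (1.2 equiv), acetone, 0 °C → rt
Reagents that add atoms: none
Why: Williamson O-alkylation of a salicylaldehyde phenoxide with a very reactive phenacyl bromide; mild carbonate at or below room temperature is used so that the ether does not go on to intramolecular aldol condensation (Rap–Stoermer benzofuran formation).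

**Step 7**
Reactants: 10 4-methoxy-2-[2-oxo-2-(2,4,5-trimethoxyphenyl)ethoxy]-3,6-di(propan-2-yloxy)benzaldehyde
Product: 11 rac-3-hydroxy-7-methoxy-5,8-di(propan-2-yloxy)-3-(2,4,5-trimethoxyphenyl)-2,3-dihydro-4H-chromen-4-one
Conditions: 2-(pentafluorophenyl)-6,7-dihydro-5H-pyrrolo[2,1-c][1,2,4]triazol-2-ium tetrafluoroborate (20 mol %), Et3N (20 mol %), degassed toluene (0.05 M), rt → 40 °C, Ar
Reagents that add atoms: none
Why: Et3N deprotonates the triazolium salt to the triazolylidene, which adds to the aldehyde carbon; proton transfer gives the enaminol (Breslow intermediate), an acyl anion equivalent at C4. This carbon attacks the tethered ketone carbon C3 in a 6-exo-trig closure that forms the C3–C4 bond and ring C, and proton transfer with loss of the carbene releases the alpha-ketol. The closest known reaction type is the carbene-catalysed intramolecular crossed aldehyde–ketone benzoin reaction of 2-(2-oxo-2-arylethoxy)benzaldehydes to 3-aryl-3-hydroxychroman-4-ones. The new stereocentre at C3 is set without control, since the catalyst is achiral and the centre is removed in step 8. The step needs cross coupling to win over aldehyde self-condensation and over base-induced aldol closure of the OCH2 group onto the aldehyde. The six-membered tether makes the cross coupling intramolecular, and the two ortho oxygen substituents slow any bimolecular reaction of the aldehyde. The acidic N-pentafluorophenyl triazolium allows a weak amine base, which keeps the enolate concentration low, and the small bicyclic carbene is chosen because the aldehyde is 2,6-disubstituted. Degassing prevents oxidation of the enaminol to the carboxylic acid.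

**Step 8**
Reactants: 11 rac-3-hydroxy-7-methoxy-5,8-di(propan-2-yloxy)-3-(2,4,5-trimethoxyphenyl)-2,3-dihydro-4H-chromen-4-one
Product: 12 7-methoxy-5,8-di(propan-2-yloxy)-3-(2,4,5-trimethoxyphenyl)-4H-chromen-4-one
Conditions: SOCl2, pyridine, CH2Cl2, 0 °C → rt
Reagents that add atoms: none
Why: Dehydration of a tertiary benzylic alpha-ketol through its chlorosulfite; ionisation is helped by the electron-rich aryl group, the only beta-hydrogens are on C2 and their loss is helped by O1, so the chromone C2=C3 bond forms and the stereocentre disappears. Pyridine buffers the HCl so that the isopropyl ethers remain.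

**Step 9**
Reactants: 12 7-methoxy-5,8-di(propan-2-yloxy)-3-(2,4,5-trimethoxyphenyl)-4H-chromen-4-one
Product: 13 5,8-dihydroxy-7-methoxy-3-(2,4,5-trimethoxyphenyl)-4H-chromen-4-one
Conditions: BCl3 (1 M in CH2Cl2, 4 equiv), CH2Cl2, −78 → 0 °C; then H2O
Reagents that add atoms: none
Why: Lewis acid cleavage of aryl isopropyl ethers; the secondary alkyl–oxygen bonds ionise far more easily than methyl–oxygen bonds and the C5 ether is further activated by chelation to the C4 carbonyl. No methyl ether lies next to a carbonyl group, so the four methoxy groups should survive.

**Step 10**
Reactants: 13 5,8-dihydroxy-7-methoxy-3-(2,4,5-trimethoxyphenyl)-4H-chromen-4-one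
Product: 14 7-methoxy-3-(2,4,5-trimethoxyphenyl)-4H-chromene-4,5,8-trione
Conditions: Ag2O, Na2SO4, CH2Cl2, rt, dark
Reagents that add atoms: none
Why: Oxidation of a para-hydroquinone to the para-quinone with Ag2O, a mild heterogeneous oxidant that should leave ring B alone; stronger one-electron oxidants could attack its 2',5'-dimethoxy pattern.

**Step 11**
Reactants: 15 prenyl bromide (1-bromo-3-methylbut-2-ene)
Product: 17 tributyl(3-methylbut-2-en-1-yl)stannane, via prenylmagnesium bromide 16 (not isolated)
Conditions: Mg turnings, Bu3SnCl, THF, 0 °C → rt (Barbier conditions, slow addition of 15)
Reagents that add atoms: tributyltin chloride, CCCC[Sn](Cl)(CCCC)CCCC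
Why: Barbier-type formation of the allylic Grignard reagent in the presence of the tin chloride, which traps it as it forms and so suppresses Wurtz coupling; the primary stannane is the favoured isomer because the tertiary allylic stannane is far more hindered.

**Step 12**
Reactants: 14 7-methoxy-3-(2,4,5-trimethoxyphenyl)-4H-chromene-4,5,8-trione; 17 tributyl(3-methylbut-2-en-1-yl)stannane
Product: 19 5,8-dihydroxy-7-methoxy-6-(3-methylbut-2-en-1-yl)-3-(2,4,5-trimethoxyphenyl)-4H-chromen-4-one, via 6-prenylquinone 18 (not isolated)
Conditions: BF3·OEt2 (2 equiv), CH2Cl2, −78 → −40 °C; aq. KF; then aq. Na2S2O4/EtOAc, Ar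
Reagents that add atoms: none
Why: Lewis acid-mediated addition of an allylic stannane to a quinone: the BF3-activated quinone is attacked at a carbonyl carbon by the gamma-carbon of 17 and the adduct rearranges by a [3,3] shift, which places the linear prenyl group on C6, the only ring A carbon that carries hydrogen and can therefore re-aromatise; adducts at blocked carbons revert. The hydroquinone exchanges oxidation level with unreacted 14, so part of the material is present as the quinone 18, and the dithionite wash returns it to 19.

## Compound list

1 | 2,6-dimethoxy-1,4-benzoquinone | COC1=CC(=O)C=C(OC)C1=O | starting material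
2 | 2,6-dimethoxybenzene-1,4-diol | COc1cc(O)cc(OC)c1O | intermediate
3 | 1,3-dimethoxy-2,5-di(propan-2-yloxy)benzene | COc1cc(OC(C)C)cc(OC)c1OC(C)C | intermediate
4 | 3-methoxy-2,5-di(propan-2-yloxy)phenol | COc1cc(OC(C)C)cc(O)c1OC(C)C | intermediate
5 | 2-(hydroxymethyl)-5-methoxy-3,6-di(propan-2-yloxy)phenol (as its magnesium salt, not isolated) | OCc1c(O)c(OC(C)C)c(OC)cc1OC(C)C | intermediate
6 | 2-hydroxy-4-methoxy-3,6-di(propan-2-yloxy)benzaldehyde | O=Cc1c(O)c(OC(C)C)c(OC)cc1OC(C)C | intermediate
7 | 1,2,4-trimethoxybenzene | COc1ccc(OC)c(OC)c1 | starting material
8 | bromoacetyl bromide | BrCC(Br)=O | starting material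
9 | 2-bromo-1-(2,4,5-trimethoxyphenyl)ethan-1-one | COc1cc(OC)c(C(=O)CBr)cc1OC | intermediate
10 | 4-methoxy-2-[2-oxo-2-(2,4,5-trimethoxyphenyl)ethoxy]-3,6-di(propan-2-yloxy)benzaldehyde | CC(C)Oc1cc(OC)c(OC(C)C)c(OCC(=O)c2cc(OC)c(OC)cc2OC)c1C=O | intermediate
11 | rac-3-hydroxy-7-methoxy-5,8-di(propan-2-yloxy)-3-(2,4,5-trimethoxyphenyl)-2,3-dihydro-4H-chromen-4-one (racemate, C3 unassigned) | COc1cc(OC)c(C2(O)COc3c(OC(C)C)c(OC)cc(OC(C)C)c3C2=O)cc1OC | intermediate
12 | 7-methoxy-5,8-di(propan-2-yloxy)-3-(2,4,5-trimethoxyphenyl)-4H-chromen-4-one | COc1cc(OC)c(-c2coc3c(OC(C)C)c(OC)cc(OC(C)C)c3c2=O)cc1OC | intermediate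
13 | 5,8-dihydroxy-7-methoxy-3-(2,4,5-trimethoxyphenyl)-4H-chromen-4-one | COc1cc(OC)c(-c2coc3c(O)c(OC)cc(O)c3c2=O)cc1OC | intermediate
14 | 7-methoxy-3-(2,4,5-trimethoxyphenyl)-4H-chromene-4,5,8-trione | COc1cc(OC)c(C2=COC3=C(C2=O)C(=O)C=C(OC)C3=O)cc1OC | intermediate
15 | prenyl bromide (1-bromo-3-methylbut-2-ene) | CC(C)=CCBr | starting material
16 | prenylmagnesium bromide (not isolated) | CC(C)=CC[Mg]Br | intermediate
17 | tributyl(3-methylbut-2-en-1-yl)stannane | CCCC[Sn](CCCC)(CCCC)CC=C(C)C | intermediate
18 | 7-methoxy-6-(3-methylbut-2-en-1-yl)-3-(2,4,5-trimethoxyphenyl)-4H-chromene-4,5,8-trione (not isolated) | COc1cc(OC)c(C2=COC3=C(C2=O)C(=O)C(CC=C(C)C)=C(OC)C3=O)cc1OC | intermediate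
19 | 5,8-dihydroxy-7-methoxy-6-(3-methylbut-2-en-1-yl)-3-(2,4,5-trimethoxyphenyl)-4H-chromen-4-one | COc1cc(OC)c(-c2coc3c(O)c(OC)c(CC=C(C)C)c(O)c3c2=O)cc1OC | target

## Step count and least certain steps

Total: 12 steps. Longest linear sequence: 10 steps (steps 1–4, 6–10 and 12, from 1). Steps 5 and 11 are one-step side branches.

**Step 7 (key step).** Carbene addition to the doubly ortho-substituted aldehyde may be slow. Base-induced aldol closure of the OCH2 group onto the aldehyde, or oxidation of the enaminol, could then overtake the benzoin closure, and the electron-rich aryl ketone is a weak acceptor. Fallback: from 10, the same C3–C4 bond is made reductively by an intramolecular ketyl–carbonyl (pinacol) coupling with SmI2 in THF at −78 °C. This should give 7-methoxy-5,8-di(propan-2-yloxy)-3-(2,4,5-trimethoxyphenyl)-3,4-dihydro-2H-chromene-3,4-diol F1 as a mixture of diastereomers. Parikh–Doering oxidation (SO3·pyridine, DMSO, Et3N) of its secondary benzylic C4 alcohol, which does not cleave the glycol, converges both diastereomers on 11.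

**Step 12.** The stannane may react through the wrong end and deliver a 1,1-dimethylallyl group. The first carbonyl adduct may also fail to rearrange, or BF3 may induce cyclisation of the new prenyl group onto the C5 oxygen. Fallback: from 14, the same Lewis acid allylation is run with commercial allyltributylstannane, which has no alpha/gamma ambiguity and gives no tertiary cation. With the same KF and dithionite work-up it should give 5,8-dihydroxy-7-methoxy-6-(prop-2-en-1-yl)-3-(2,4,5-trimethoxyphenyl)-4H-chromen-4-one F2. Olefin cross-metathesis of F2 with 2-methylbut-2-ene, using the second-generation Grubbs catalyst RuCl2(=CHPh)(PCy3)(H2IMes) under argon, then turns allyl into prenyl and arrives at 19.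

**Step 3.** The thiolate may attack the isopropyl group of the twisted central ether, or a second methyl group may be lost. Fallback: from 3, the order is reversed. Vilsmeier–Haack formylation (POCl3, DMF) at the only type of free ring carbon should give 2,4-dimethoxy-3,6-di(propan-2-yloxy)benzaldehyde F3. Chelation-controlled demethylation with MgI2 etherate then removes the methyl ether ortho to the aldehyde: iodide attacks CH3 much faster than the secondary carbon of the other ortho ether. This arrives at 6 and bypasses 4 and step 4.

**Step 6.** The product may undergo intramolecular aldol condensation of the phenacyl methylene with the ortho aldehyde under the basic alkylation conditions, ending in a 2-aroylbenzofuran. Fallback: from 9, displacement with HCO2Na in aqueous ethanol gives 2-oxo-2-(2,4,5-trimethoxyphenyl)ethyl formate F4, which is not isolated and is solvolysed in the same flask to 2-hydroxy-1-(2,4,5-trimethoxyphenyl)ethan-1-one F5. Mitsunobu etherification of F5 with the phenol 6 (PPh3, diisopropyl azodicarboxylate, THF, 0 °C) forms the O1–C2 bond without carbonate base and arrives at 10.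

**Step 5.** AlCl3 may cleave the methyl ether ortho to the new ketone, and halide exchange or a second acylation may complicate the product. Fallback: from 7, carbon–carbon and carbon–bromine bonds are made separately. Acetylation with Ac2O and ZnCl2 gives 1-(2,4,5-trimethoxyphenyl)ethan-1-one F6, and side-chain bromination with phenyltrimethylammonium tribromide in THF arrives at 9.

## Further compounds

F1 | step 7 | 7-methoxy-5,8-di(propan-2-yloxy)-3-(2,4,5-trimethoxyphenyl)-3,4-dihydro-2H-chromene-3,4-diol (racemic mixture of diastereomers, both converge on 11) | COc1cc(OC)c(C2(O)COc3c(OC(C)C)c(OC)cc(OC(C)C)c3C2O)cc1OC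
F2 | step 12 | 5,8-dihydroxy-7-methoxy-6-(prop-2-en-1-yl)-3-(2,4,5-trimethoxyphenyl)-4H-chromen-4-one | COc1cc(OC)c(-c2coc3c(O)c(OC)c(CC=C)c(O)c3c2=O)cc1OC
F3 | step 3 | 2,4-dimethoxy-3,6-di(propan-2-yloxy)benzaldehyde | O=Cc1c(OC)c(OC(C)C)c(OC)cc1OC(C)C
F4 | step 6 | 2-oxo-2-(2,4,5-trimethoxyphenyl)ethyl formate | O=COCC(=O)c1cc(OC)c(OC)cc1OC
F5 | step 6 | 2-hydroxy-1-(2,4,5-trimethoxyphenyl)ethan-1-one | OCC(=O)c1cc(OC)c(OC)cc1OC
F6 | step 5 | 1-(2,4,5-trimethoxyphenyl)ethan-1-one | CC(=O)c1cc(OC)c(OC)cc1OC
A1 | alternative 1 | 7-methoxy-6-(3-methylbut-2-en-1-yl)chroman-4-one-5,8-diol ethylene ketal | Oc1c(CC=C(C)C)c(OC)c(O)c2OCCC3(OCCO3)c12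
A2 | alternative 1 | 4-hydroxy-3-methoxy-2-(3-methylbut-2-en-1-yl)-4-(1,4,8-trioxaspiro[4.5]dec-6-en-7-yl)cyclobut-2-en-1-one (racemic) | O=C1C(CC=C(C)C)=C(OC)C1(O)C2=CC3(CCO2)OCCO3
A3 | alternative 1 | 3-methoxy-4-(3-methylbut-2-en-1-yl)cyclobut-3-ene-1,2-dione | COC1=C(CC=C(C)C)C(=O)C1=O
A4 | alternative 1 | 1,4,8-trioxaspiro[4.5]dec-6-ene | C1=CC2(CCO1)OCCO2
A5 | alternative 2 | 3,4-di(propan-2-yloxy)-5-methoxy-6-(3-methylbut-2-en-1-yl)phenol | CC(C)Oc1cc(O)c(CC=C(C)C)c(OC)c1OC(C)C
A6 | alternative 2 | 2,3-di(propan-2-yloxy)cyclobut-2-en-1-one | O=C1CC(OC(C)C)=C1OC(C)C
A7 | alternative 2 | 1-methoxy-5-methylhex-4-en-1-yne | COC#CCC=C(C)C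
A8 | alternative 3 | 7-methoxy-5,8-di(propan-2-yloxy)-3-(2,4,5-trimethoxyphenyl)-4H-chromen-4-one (identical with 12) | COc1cc(OC)c(-c2coc3c(OC(C)C)c(OC)cc(OC(C)C)c3c2=O)cc1OC
A9 | alternative 3 | (2Z)-3-[3-methoxy-2,5-di(propan-2-yloxy)phenoxy]-2-(2,4,5-trimethoxyphenyl)prop-2-enoic acid | OC(=O)/C(=C\Oc1cc(OC(C)C)cc(OC)c1OC(C)C)c1cc(OC)c(OC)cc1OC
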